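**Retrosynthetic overview**
1. Pseudopentafuhalol D ⇐ undecamethyl ether 24 by global O-demethylation. Rings A, C, D and E are bought as oxygenated benzenes; ring B is the only ring built and is formed last.
2. The strategy rests on ring B, which carries vicinal aryloxy groups at B1 (to ring A) and B2 (to ring C) next to meta hydroxyls at B3 and B5. It is cut at B1–B2 and B3–B4: B2–B3 come from the CDE aryloxyacetate 11, and B1, B6, B5, B4 from 4-(2,4,6-trimethoxyphenoxy)but-3-yn-2-one 20 (Michael addition, Claisen closure, tautomerisation).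
3. 11 ⇐ CDE phenol 9 + methyl bromoacetate; 9 ⇐ two rounds of Ullmann etherification of a bromobenzaldehyde, each followed by Baeyer–Villiger conversion of CHO into OH (E + D, then + C).
4. 20 ⇐ 2,4,6-trimethoxyphenol via its (E)-1,2-dichlorovinyl ether, the lithium aryloxyacetylide, acetaldehyde and MnO2 oxidation.

Key step: step 9

Assumption: dienolate 22 is drawn without alkene geometry because its delocalised anion should equilibrate the geometry about B1–B6 and B2–B1 before ring closure; 19 is carried as the racemate because its carbinol centre is oxidised away in step 8.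

**Step 1**
Reactants: 1 2-bromo-3,4,5-trimethoxybenzaldehyde; 2 3,4,5-trimethoxyphenol
Product: 3 DE aldehyde 3,4,5-trimethoxy-2-(3,4,5-trimethoxyphenoxy)benzaldehyde
Conditions: CuI (10 mol%), picolinic acid (20 mol%), K3PO4, DMSO, 90 °C, argon
Reagents that add atoms: none
Why: Ullmann-type copper-catalysed C–O coupling, in which the bromide is activated by its ortho formyl group, phenol 2 is unhindered, and the picolinate ligand tolerates the flanking methoxy group.

**Step 2**
Reactants: 3 DE aldehyde
Product: 5 DE phenol 3,4,5-trimethoxy-2-(3,4,5-trimethoxyphenoxy)phenol, via aryl formate 4 (not isolated)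
Conditions: mCPBA, CH2Cl2, 0 °C to rt; aq. NaHCO3 wash; K2CO3 (cat.), MeOH, rt
Reagents that add atoms: mCPBA, OOC(=O)c1cccc(Cl)c1
Why: Baeyer–Villiger (Dakin-type) oxidation, in which the electron-rich aryl group with ortho and para oxygen donors should migrate in preference to hydride, and the resulting formate is cleaved by methanolysis.

**Step 3**
Reactants: 5 DE phenol; 6 3-bromo-4,5-dimethoxybenzaldehyde
Product: 7 CDE aldehyde 3,4-dimethoxy-5-[3,4,5-trimethoxy-2-(3,4,5-trimethoxyphenoxy)phenoxy]benzaldehyde
Conditions: CuI (10 mol%), picolinic acid (20 mol%), K3PO4, DMSO, 100 °C, argon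
Reagents that add atoms: none
Why: Ullmann-type C–O coupling with a ligand system suited to an ortho-substituted phenol and an ortho-substituted aryl bromide, the formyl group making 6 the electron-poor, more reactive partner.

**Step 4**
Reactants: 7 CDE aldehyde
Product: 9 CDE phenol 3,4-dimethoxy-5-[3,4,5-trimethoxy-2-(3,4,5-trimethoxyphenoxy)phenoxy]phenol, via aryl formate 8 (not isolated)
Conditions: mCPBA, CH2Cl2, 0 °C to rt; aq. NaHCO3 wash; K2CO3 (cat.), MeOH, rt
Reagents that add atoms: mCPBA, OOC(=O)c1cccc(Cl)c1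
Why: Baeyer–Villiger (Dakin-type) oxidation driven by the para methoxy group, as in the conversion of 3,4,5-trialkoxybenzaldehydes into their phenols, which places the free hydroxyl at C1 of ring C.

**Step 5**
Reactants: 9 CDE phenol; 10 methyl bromoacetate
Product: 11 methyl 2-{3,4-dimethoxy-5-[3,4,5-trimethoxy-2-(3,4,5-trimethoxyphenoxy)phenoxy]phenoxy}acetate
Conditions: K2CO3, acetone, reflux
Reagents that add atoms: none
Why: Williamson etherification (SN2) of the only phenoxide in the molecule with an α-bromo ester.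

**Step 6**
Reactants: 12 2,4,6-trimethoxyphenol; 13 trichloroethylene
Product: 15 2-[(E)-1,2-dichloroethenoxy]-1,3,5-trimethoxybenzene, via dichloroacetylene 14 (not isolated)
Conditions: K2CO3, DMF, 70 °C
Reagents that add atoms: none
Why: Base-induced dehydrochlorination of trichloroethylene gives dichloroacetylene, to which the phenoxide adds anti to give the (E)-dichlorovinyl ether, a known preparation of aryl 1,2-dichlorovinyl ethers.

**Step 7**
Reactants: 15 dichlorovinyl ether; 16 acetaldehyde
Product: 19 racemic 4-(2,4,6-trimethoxyphenoxy)but-3-yn-2-ol, via chloroalkynyl ether 17 (not isolated), via lithium acetylide 18 (not isolated)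
Conditions: nBuLi (2.2 equiv), THF, −78 °C; MeCHO, −78 °C; H2O
Reagents that add atoms: none
Why: Deprotonation and β-elimination give the chloroalkyne, lithium–chlorine exchange gives the lithium aryloxyacetylide (the standard dichlorovinyl ether route to metallated ynol ethers), and 1,2-addition to the aldehyde gives the carbinol as a racemate.

**Step 8**
Reactants: 19 racemic 4-(2,4,6-trimethoxyphenoxy)but-3-yn-2-ol
Product: 20 4-(2,4,6-trimethoxyphenoxy)but-3-yn-2-one
Conditions: activated MnO2, CH2Cl2, rt; filtration through Celite, concentration cold, used at once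
Reagents that add atoms: none
Why: MnO2 oxidation of a propargylic alcohol under neutral, anhydrous, heterogeneous conditions, so the hydration-prone push–pull ynone should be obtained by filtration alone.

**Step 9**
Reactants: 11 CDE aryloxyacetate; 20 aryloxy ynone
Product: 24 undeca-O-methyl pentamer 4-{3,4-dimethoxy-5-[3,4,5-trimethoxy-2-(3,4,5-trimethoxyphenoxy)phenoxy]phenoxy}-5-(2,4,6-trimethoxyphenoxy)benzene-1,3-diol, via lithium ester enolate 21 (not isolated), via lithium dienolate 22 (not isolated), via cyclohexenedione 23 (not isolated)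
Conditions: LiN(SiMe3)2 (1.05 equiv), THF, −78 °C; 20 (1.2 equiv), −78 to 0 °C; KOtBu (3 equiv), tBuOH, 0 to 50 °C; 1 M HCl to pH 4
Reagents that add atoms: none
Why: The lithium enolate 21 should add through its α-carbon to the aryloxy-bearing β-carbon of ynone 20 (bond B2–B1), and the allenolate is quenched by proton transfer from the now doubly activated B2–H to give the delocalised dienolate 22, in which the ring A oxygen sits on an sp2 carbon and is retained. Under KOtBu/tBuOH this anion equilibrates with its methyl-ketone (B4) enolate tautomer, which attacks the ester carbonyl in a 6-(enolendo)-exo-trig Claisen closure (bond B4–B3) with loss of methoxide, and dione 23 tautomerises to the resorcinol. The closest known reaction type is the Michael–Claisen synthesis of resorcinols from but-3-yn-2-ones and ester or malonate enolates. No stereocentre remains, because B2 becomes aromatic, so no stereocontrol is required. The step needs 1,4- over 1,2-addition, which the ynylogous-ester polarisation of 20 (deactivated carbonyl, oxocarbenium-like β-carbon) and the reversibility of a lithium aldolate on warming should secure. It also needs C- over O-cyclisation, which is secured because an α-pyranone would be reopened by alkoxide whereas formation of the aromatic phenoxide is irreversible.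

**Step 10**
Reactants: 24 undeca-O-methyl pentamer
Product: 25 pseudopentafuhalol D
Conditions: BBr3 (excess), CH2Cl2, −78 °C to rt; MeOH, −78 °C, co-evaporation with MeOH; reversed-phase chromatography under argon
Reagents that add atoms: none
Why: Lewis-acid ether cleavage in which bromide attacks the methyl group of each BBr3-complexed aryl methyl ether (SN2), whereas the diaryl ether oxygens carry only sp2 carbons and cannot be cleaved this way; methanol removes boron from the catechol and pyrogallol units as B(OMe)3.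

**Compound list**
1 | 2-bromo-3,4,5-trimethoxybenzaldehyde | O=Cc1cc(OC)c(OC)c(OC)c1Br | starting material
2 | 3,4,5-trimethoxyphenol | COc1cc(O)cc(OC)c1OC | starting material
3 | 3,4,5-trimethoxy-2-(3,4,5-trimethoxyphenoxy)benzaldehyde (DE aldehyde) | O=Cc1cc(OC)c(OC)c(OC)c1Oc1cc(OC)c(OC)c(OC)c1 | intermediate
4 | 3,4,5-trimethoxy-2-(3,4,5-trimethoxyphenoxy)phenyl formate | O=COc1cc(OC)c(OC)c(OC)c1Oc1cc(OC)c(OC)c(OC)c1 | intermediate
5 | 3,4,5-trimethoxy-2-(3,4,5-trimethoxyphenoxy)phenol (DE phenol) | Oc1cc(OC)c(OC)c(OC)c1Oc1cc(OC)c(OC)c(OC)c1 | intermediate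
6 | 3-bromo-4,5-dimethoxybenzaldehyde | O=Cc1cc(Br)c(OC)c(OC)c1 | starting material
7 | 3,4-dimethoxy-5-[3,4,5-trimethoxy-2-(3,4,5-trimethoxyphenoxy)phenoxy]benzaldehyde (CDE aldehyde) | O=Cc1cc(OC)c(OC)c(Oc2cc(OC)c(OC)c(OC)c2Oc2cc(OC)c(OC)c(OC)c2)c1 | intermediate
8 | 3,4-dimethoxy-5-[3,4,5-trimethoxy-2-(3,4,5-trimethoxyphenoxy)phenoxy]phenyl formate | O=COc1cc(OC)c(OC)c(Oc2cc(OC)c(OC)c(OC)c2Oc2cc(OC)c(OC)c(OC)c2)c1 | intermediate
9 | 3,4-dimethoxy-5-[3,4,5-trimethoxy-2-(3,4,5-trimethoxyphenoxy)phenoxy]phenol (CDE phenol) | Oc1cc(OC)c(OC)c(Oc2cc(OC)c(OC)c(OC)c2Oc2cc(OC)c(OC)c(OC)c2)c1 | intermediate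
10 | methyl bromoacetate | COC(=O)CBr | starting material
11 | methyl 2-{3,4-dimethoxy-5-[3,4,5-trimethoxy-2-(3,4,5-trimethoxyphenoxy)phenoxy]phenoxy}acetate | COC(=O)COc1cc(OC)c(OC)c(Oc2cc(OC)c(OC)c(OC)c2Oc2cc(OC)c(OC)c(OC)c2)c1 | intermediate
12 | 2,4,6-trimethoxyphenol | COc1cc(OC)c(O)c(OC)c1 | starting material
13 | trichloroethylene | ClC=C(Cl)Cl | starting material
14 | dichloroacetylene | ClC#CCl | intermediate
15 | 2-[(E)-1,2-dichloroethenoxy]-1,3,5-trimethoxybenzene | Cl/C=C(/Cl)Oc1c(OC)cc(OC)cc1OC | intermediate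
16 | acetaldehyde | CC=O | starting material
17 | 2-(chloroethynyloxy)-1,3,5-trimethoxybenzene | ClC#COc1c(OC)cc(OC)cc1OC | intermediate
18 | lithium (2,4,6-trimethoxyphenoxy)acetylide | [Li]C#COc1c(OC)cc(OC)cc1OC | intermediate
19 | racemic 4-(2,4,6-trimethoxyphenoxy)but-3-yn-2-ol | CC(O)C#COc1c(OC)cc(OC)cc1OC | intermediate
20 | 4-(2,4,6-trimethoxyphenoxy)but-3-yn-2-one | CC(=O)C#COc1c(OC)cc(OC)cc1OC | intermediate
21 | lithium enolate of ester 11 | COC(O[Li])=COc1cc(OC)c(OC)c(Oc2cc(OC)c(OC)c(OC)c2Oc2cc(OC)c(OC)c(OC)c2)c1 | intermediate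
22 | lithium dienolate of methyl 2-(CDE-aryloxy)-3-(2,4,6-trimethoxyphenoxy)-5-oxohex-3-enoate (alkene geometry equilibrating) | COC(O[Li])=C(Oc1cc(OC)c(OC)c(Oc2cc(OC)c(OC)c(OC)c2Oc2cc(OC)c(OC)c(OC)c2)c1)C(Oc1c(OC)cc(OC)cc1OC)=CC(C)=O | intermediate
23 | 4-(CDE-aryloxy)-5-(2,4,6-trimethoxyphenoxy)cyclohex-5-ene-1,3-dione | O=C1CC(=O)C(Oc2cc(OC)c(OC)c(Oc3cc(OC)c(OC)c(OC)c3Oc3cc(OC)c(OC)c(OC)c3)c2)C(Oc2c(OC)cc(OC)cc2OC)=C1 | intermediate
24 | 4-{3,4-dimethoxy-5-[3,4,5-trimethoxy-2-(3,4,5-trimethoxyphenoxy)phenoxy]phenoxy}-5-(2,4,6-trimethoxyphenoxy)benzene-1,3-diol (undeca-O-methyl pentamer) | COc1cc(OC)c(Oc2cc(O)cc(O)c2Oc2cc(OC)c(OC)c(Oc3cc(OC)c(OC)c(OC)c3Oc3cc(OC)c(OC)c(OC)c3)c2)c(OC)c1 | intermediate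
25 | pseudopentafuhalol D | Oc1cc(O)c(Oc2cc(O)cc(O)c2Oc2cc(O)c(O)c(Oc3cc(O)c(O)c(O)c3Oc3cc(O)c(O)c(O)c3)c2)c(O)c1 | target

**Step count**
Total steps: 10. Longest linear sequence: 7 steps (1, 2, 3, 4, 5, 9, 10); the ynone branch (6, 7, 8) joins at step 9.

**Steps most likely to fail**

Step 9 (key step). Several processes may intervene:
- proton transfer from the acetyl group of 20 to enolate 21;
- 1,2-addition that does not revert;
- expulsion of 2,4,6-trimethoxyphenoxide from the allenolate by addition–elimination;
- O-acylation to an α-pyranone that is not reopened.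

The fallback sets out from 11 and comes back at 24 by a stepwise Mukaiyama–Michael sequence. Ester 11 is converted with LiN(SiMe3)2 and Me3SiCl in THF at −78 °C into its trimethylsilyl ketene acetal F1. F1 is added to 20 with catalytic Me3SiOTf in CH2Cl2 at −78 °C; the silylated carbonyl makes the aryloxy-bearing carbon an oxocarbenium-type electrophile, and no basic allenolate is formed. Aqueous work-up should give the neutral keto ester methyl 2-(CDE-aryloxy)-3-(2,4,6-trimethoxyphenoxy)-5-oxohex-3-enoate F2. F2 is isolated and cyclised in a separate operation with KOtBu in tBuOH/THF to give 24.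

Step 8. The push–pull alkyne may be hydrated to the aryl acetoacetate on the oxidant surface or on concentration, or 20 may oligomerise before use. The fallback sets out from 12 and comes back at dienolate 22 inside step 9, using an ynone surrogate of the same oxidation level. Acetyl chloride and 1,1-dichloroethene with AlCl3 in CH2Cl2 give 4,4,4-trichlorobutan-2-one F3, which loses HCl on distillation to give 4,4-dichlorobut-3-en-2-one F4. The potassium salt of 12 (K2CO3, acetone, 0 °C) displaces one chloride by addition–elimination to give 4-chloro-4-(2,4,6-trimethoxyphenoxy)but-3-en-2-one F5, a storable vinylogous acid chloride. Enolate 21, with a second equivalent of LiN(SiMe3)2, then displaces the remaining chloride (the better leaving group) to give 22, which is carried on with KOtBu as in step 9 to give 24.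

Step 10. Cleavage of the eleven methyl ethers may stop short, and the free tridecaphenol may be oxidised by air or lost by adsorption during isolation. The fallback sets out from 24 and comes back at 25 by a derivatise–purify–release sequence. After the BBr3 treatment and methanol quench, the crude phenol is acetylated at once (Ac2O, pyridine) to trideca-O-acetyl pseudopentafuhalol D F6, which is stable and separable on silica from under-demethylated material (this is resubjected to BBr3). F6 is then deacetylated under non-oxidising acidic conditions (HCl generated from AcCl in degassed MeOH, argon, rt) to give 25.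

**Further compounds**
F1 | step 9 | trimethylsilyl ketene acetal of ester 11 | COC(O[Si](C)(C)C)=COc1cc(OC)c(OC)c(Oc2cc(OC)c(OC)c(OC)c2Oc2cc(OC)c(OC)c(OC)c2)c1
F2 | step 9 | methyl 2-(CDE-aryloxy)-3-(2,4,6-trimethoxyphenoxy)-5-oxohex-3-enoate | COC(=O)C(Oc1cc(OC)c(OC)c(Oc2cc(OC)c(OC)c(OC)c2Oc2cc(OC)c(OC)c(OC)c2)c1)C(Oc1c(OC)cc(OC)cc1OC)=CC(C)=O
F3 | step 8 | 4,4,4-trichlorobutan-2-one | CC(=O)CC(Cl)(Cl)Cl
F4 | step 8 | 4,4-dichlorobut-3-en-2-one | CC(=O)C=C(Cl)Cl
F5 | step 8 | 4-chloro-4-(2,4,6-trimethoxyphenoxy)but-3-en-2-one | CC(=O)C=C(Cl)Oc1c(OC)cc(OC)cc1OC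
F6 | step 10 | trideca-O-acetyl pseudopentafuhalol D | CC(=O)Oc1cc(OC(C)=O)c(Oc2cc(OC(C)=O)cc(OC(C)=O)c2Oc2cc(OC(C)=O)c(OC(C)=O)c(Oc3cc(OC(C)=O)c(OC(C)=O)c(OC(C)=O)c3Oc3cc(OC(C)=O)c(OC(C)=O)c(OC(C)=O)c3)c2)c(OC(C)=O)c1
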